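(The earlier runs and the new flask are simulated for an exercise, and the scatter is random.)

Amounts first: Sunday's flask holds 0.050 M of each mirror-image substrate and 0.0300 M of coupling partner. I count one substrate molecule consumed for each molecule of coupling partner, so I carry one quantity, the coupling budget b, which is the coupling partner charged as a percentage of both substrates together:

b = 30.0 %

| flask | left-handed substrate | right-handed substrate | coupling partner | free catalyst | remark | time |
|---|---|---|---|---|---|---|
| Sunday's | 0.050 M | 0.050 M | 0.030 M | 0.25 mM | the very flask that is asked about, followed so far |  |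
| Saturday's | 0.075 M | 0.075 M | 0.030 M | 0.25 mM | run made earlier |  |
| flask | 0.050 M | 0.050 M | 0.0300 M | 0.25 mM |  | 80 min |

| run | time / min | left-handed product / % | right-handed substrate / % |
|---|---|---|---|
| Sunday's | 1.50 | 5.4 | 43.3 |
| Sunday's | 5.00 | 10.8 | 36.5 |
| Sunday's | 8.00 | 12.8 | 36.1 |
| Sunday's | 12.0 | 14.5 | 34.7 |
| Sunday's | 20.0 | 14.7 | 35.0 |
| Sunday's | 25.0 | 14.9 | 34.3 |
| Saturday's | 10.0 | 9.1 | 40.3 |
| Saturday's | 20.0 | 10.0 | 39.5 |
| Saturday's | 30.0 | 10.3 | 39.4 |
| Saturday's | 40.0 | 9.9 | 40.6 |
| Saturday's | 50.0 | 10.6 | 39.1 |
| Saturday's | 60.0 | 9.6 | 40.2 |

(standard deviation of a reading: 0.5 percentage points)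

- free catalyst is single-handed; left-handed substrate and right-handed substrate are mirror images of each other, charged as a racemate, each of them at the stated concentration

* how much left-handed product there is at 80 min, in percent of the left-handed substrate and right-handed substrate together charged
* how much right-handed substrate there is at 80 min, in percent of the left-handed substrate and right-handed substrate together charged

Each substrate makes up 50.0 % of the charge, and b is smaller, so coupling partner is the limiting reagent. The readings agree: at its last reading Sunday's flask has left-handed product plus right-handed substrate lost at 30.6 %, while Saturday's run, with a budget of 20.0 %, stands at 19.4 %.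

Two extremes bracket the flask. If left-handed substrate took the whole budget, left-handed product P would end at b and right-handed substrate S would stay at 50.0 %. If right-handed substrate took it, P would stay at nothing and S would fall to 20.0 %. Between them I define the left share f = P/b, with the symmetric case at the middle of the scale:

f = 0.5, P = 15.0 %, S = 35.0 %

Saturday's readings from 20.0 min on read

f = 0.504

so I keep the symmetric figures. Sunday's readings level within their scatter by 12.0 min, well before 80 min.

The forecast gives 14.8 % (from 14.2 % to 15.4 %) and 34.8 % (from 34.2 % to 35.4 %), slightly below my figures, with “the plateau set by stoichiometry rather than catalyst death”.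

The flask gives 14.7 % of left-handed product and 34.7 % of right-handed substrate, with 0 % of the charged coupling partner still there at 80.0 min.

    coupling partner + catalyst intermediate A → free catalyst + left-handed product (k = 9500 L mol⁻¹ min⁻¹)
    free catalyst + right-handed substrate ⇌ catalyst intermediate B (K = 47.0 L mol⁻¹, k = 1.10 × 10⁵ L mol⁻¹ min⁻¹)
    free catalyst + left-handed substrate ⇌ catalyst intermediate A (K = 31.0 L mol⁻¹, k = 6000 L mol⁻¹ min⁻¹)
    coupling partner + catalyst intermediate B → free catalyst + right-handed product (k = 4100 L mol⁻¹ min⁻¹)
    2 free catalyst ⇌ resting dimer, settled at all times (K = 2.00 × 10⁵ L mol⁻¹)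

Against b, that left-handed product is a left share of 0.490. The neighbouring flask with 0.0075 M of coupling partner has a budget of 7.50 %, and at 80.0 min it holds 4.23 % of left-handed product and 3.27 % of right-handed product, which together come to 7.50 %. Its left share is 0.564.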